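**Strategy.** Everything rests on cutting C1–C10 and C9–C11. The key step exploits the most congested part of ring B: the quaternary ring-fusion carbon C10 (methyl C20) and its neighbour C9 (side chain), which is α to C8, a carbonyl long before it becomes the exocyclic methylene. In one operation, a copper-catalysed asymmetric conjugate addition with enolate allylation joins flat 3-methylcyclohex-2-enone (ring B), a ketal-bearing Grignard reagent (C1–C4, C19) and allyl iodide (C11–C13). It makes both bonds and fixes C10 and C9. Ring A is then closed from C5 onto C4, C18 is delivered to C4 by allylboration of formaldehyde, and C5/C6 are set through an α-epoxide.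

Key step: step 2

Assumption: ketal 1 (the ethylene ketal of 5-chloropentan-2-one) is bought as such; labdane numbering and α/β (C20 = β) are used for all intermediates.

**Step 1**
Reactants: 1 2-(3-chloropropyl)-2-methyl-1,3-dioxolane
Product: 2 [3-(2-methyl-1,3-dioxolan-2-yl)propyl]magnesium chloride
Conditions: Mg turnings, I2 (cat.), THF, 45 °C; diluted with Et2O before use
Reagents that add atoms: magnesium, [Mg]
Why: Magnesium insertion into the primary C–Cl bond (Grignard formation) should proceed cleanly because the ketal is inert to the organomagnesium; no stereocentre is formed.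

**Step 2**
Reactants: 2 [3-(2-methyl-1,3-dioxolan-2-yl)propyl]magnesium chloride; 3 3-methylcyclohex-2-en-1-one; 4 allyl iodide
Product: 6 (2R,3R)-2-allyl-3-methyl-3-[3-(2-methyl-1,3-dioxolan-2-yl)propyl]cyclohexan-1-one (allyl cis to methyl), via magnesium enolate 5 (not isolated)
Conditions: Cu(OTf)2 (3 mol%), chiral 4,5-diphenylimidazolinium chloride as NHC precursor (4 mol%, enantiomer that gives 3R), Et2O, 0 °C, slow addition of 3; then 4, DMPU, 0 → 23 °C
Reagents that add atoms: none
Why: The Grignard reagent deprotonates the imidazolinium salt and reduces Cu(OTf)2 to a monovalent copper alkyl complex carrying the chiral NHC; this binds the enone as a π-complex, adds oxidatively at C10 (trivalent copper) and eliminates reductively to form C1–C10 and magnesium enolate 5, which then displaces iodide from 4 at C9 to form C9–C11. The closest known reaction type is the copper–NHC catalysed asymmetric conjugate addition of Grignard reagents to 3-substituted cyclohex-2-enones with alkylation of the enolate. No ring is closed. C10 is set by the ligand on copper, which tells apart the two faces of the flat enone, and C9 is set by the substrate, the allyl group entering anti to the bulkier C1 chain on the neighbouring quaternary carbon and therefore cis to methyl C20. The step needs 1,4- instead of 1,2-addition (copper catalysis in Et2O, slow addition), enantioface selection (ligand) and regiodefined C-allylation of the C8–C9 enolate before proton transfer (DMPU activation, excess allyl iodide).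

**Step 3**
Reactants: 6 (2R,3R)-2-allyl-3-methyl-3-[3-(2-methyl-1,3-dioxolan-2-yl)propyl]cyclohexan-1-one
Product: 8 6-allyl-5-methyl-5-[3-(2-methyl-1,3-dioxolan-2-yl)propyl]cyclohex-2-en-1-one (stereocentres as in 6), via silyl enol ether 7 (not isolated)
Conditions: LiN(iPr)2 (LDA), THF, −78 °C; TMSCl; then Pd(OAc)2, MeCN, 23 °C
Reagents that add atoms: none
Why: Saegusa–Ito oxidation: the amide base removes the accessible C7 hydrogen (C9–H is a methine wedged against quaternary C10), the trimethylsilyl enol ether is palladated at C7 and β-hydride elimination from C6 gives the C6=C7 enone without touching C9 or C10.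

**Step 4**
Reactants: 8 6-allyl-5-methyl-5-[3-(2-methyl-1,3-dioxolan-2-yl)propyl]cyclohex-2-en-1-one
Product: 9 tert-butyldimethylsilyl dienol ether of 8 with the diene C8(OTBS)=C7–C6=C5
Conditions: TBSOTf, Et3N, CH2Cl2, 0 → 23 °C
Reagents that add atoms: tert-butyldimethylsilyl trifluoromethanesulfonate, CC(C)(C)[Si](C)(C)OS(=O)(=O)C(F)(F)F
Why: Soft enolisation (silyl triflate and amine) should give the extended dienol ether by loss of a γ-hydrogen at C5, because the only α′ hydrogen (C9–H) is shielded by C10 and the allyl group and its removal would give a strained tetrasubstituted enol ether; C9 and C10 are unchanged.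

**Step 5**
Reactants: 9 tert-butyldimethylsilyl dienol ether of 8
Product: 11 1-allyl-5,8a-dimethyl-6,7,8,8a-tetrahydronaphthalen-2(1H)-one (labdane numbering: 8-oxo-4,6-diene; 9β-allyl; 10β-methyl), via cyclised ether 10 (not isolated)
Conditions: TBSOTf (0.2 equiv), 2,6-di-tert-butyl-4-methylpyridine, CH2Cl2, −78 → 0 °C; then TsOH·H2O, 23 → 40 °C
Reagents that add atoms: none
Why: Intramolecular vinylogous Mukaiyama addition: the silyl triflate opens the dioxolane to an oxocarbenium ion at C4, which is captured by the γ-carbon C5 of the dienol ether (six-membered ring, whereas attack through C7 would need an eight-membered ring); acid then expels the tertiary 2-silyloxyethoxy group (E1) with loss of H5 to give the conjugated dienone, so the transient centres at C4 and C5 disappear.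

**Step 6**
Reactants: 11 1-allyl-5,8a-dimethyl-6,7,8,8a-tetrahydronaphthalen-2(1H)-one
Product: 13 9β-allyl-4α-(hydroxymethyl)-4β,10β-dimethyl-Δ5-octalin-8-one, via allylboronate 12 (not isolated)
Conditions: CuCl (5 mol%), Xantphos (5 mol%), NaOtBu (10 mol%), B2pin2, MeOH, THF, 23 °C; solvent exchange; (CH2O)n, toluene, 80 °C; aq. NH4Cl
Reagents that add atoms: formaldehyde (from paraformaldehyde), C=O
Why: Copper-catalysed conjugate borylation should place boron on C6 (the δ-carbon C4 is fully substituted) from the α face, opposite methyl C20; the 6α-allylboronate then adds to formaldehyde through a closed six-membered (Zimmerman–Traxler type) transition state that delivers the CH2O unit to C4 on the face that carried boron, which sets C4 (C18 α, methyl C19 β) and moves the alkene to C5=C6 (allylboration).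

**Step 7**
Reactants: 13 9β-allyl-4α-(hydroxymethyl)-4β,10β-dimethyl-Δ5-octalin-8-one
Product: 14 (9β-allyl-4β,10β-dimethyl-8-oxo-Δ5-octalin-4α-yl)methyl benzoate
Conditions: BzCl, pyridine, DMAP (cat.), CH2Cl2, 0 → 23 °C
Reagents that add atoms: benzoyl chloride, O=C(Cl)c1ccccc1
Why: DMAP-catalysed acylation of the only hydroxyl group installs the C18 benzoate of the target early, where it also serves as the protecting group; no stereocentre is affected.

**Step 8**
Reactants: 14 (9β-allyl-4β,10β-dimethyl-8-oxo-Δ5-octalin-4α-yl)methyl benzoate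
Product: 15 (9β-allyl-5α,6α-epoxy-4β,10β-dimethyl-8-oxodecalin-4α-yl)methyl benzoate
Conditions: mCPBA, NaHCO3, CH2Cl2, 0 °C
Reagents that add atoms: 3-chloroperbenzoic acid, OOC(=O)c1cccc(Cl)c1
Why: Prilezhaev epoxidation: the trisubstituted C5=C6 alkene should react far faster than the monosubstituted allyl alkene, and the peracid approaches from the α face because the β face is covered by the axial C19 and C20 methyl groups, giving the 5α,6α-epoxide.

**Step 9**
Reactants: 15 (9β-allyl-5α,6α-epoxy-4β,10β-dimethyl-8-oxodecalin-4α-yl)methyl benzoate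
Product: 16 (9β-allyl-6α-hydroxy-4β,10β-dimethyl-8-oxo-5αH-decalin-4α-yl)methyl benzoate
Conditions: Cp2TiCl2, Mn, H2O, THF, 23 °C; dil. HCl work-up
Reagents that add atoms: none
Why: Titanocene-mediated reductive epoxide opening (Nugent–RajanBabu type): trivalent titanium (Cp2TiCl) cleaves the C5–O bond to the tertiary C5 radical, which should take a hydrogen atom from titanium-bound water on the open α face to give the trans ring fusion (5α-H), while the untouched C6–O bond keeps the 6α configuration; ketone, ester and terminal alkene are inert.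

**Step 10**
Reactants: 16 (9β-allyl-6α-hydroxy-4β,10β-dimethyl-8-oxo-5αH-decalin-4α-yl)methyl benzoate
Product: 17 (9β-allyl-6α-hydroxy-4β,10β-dimethyl-8-methylidene-5αH-decalin-4α-yl)methyl benzoate
Conditions: Zn, CH2Br2, TiCl4, THF/CH2Cl2, 0 → 23 °C
Reagents that add atoms: dibromomethane, BrCBr
Why: Lombardo–Takai methylenation: the non-basic zinc/titanium methylene reagent should convert the hindered, enolisable C8 ketone into the exocyclic alkene without epimerising C9, eliminating the β-hydroxyl or touching the benzoate.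

**Step 11**
Reactants: 17 (9β-allyl-6α-hydroxy-4β,10β-dimethyl-8-methylidene-5αH-decalin-4α-yl)methyl benzoate
Product: 19 [6α-hydroxy-9β-(3-hydroxypropyl)-4β,10β-dimethyl-8-methylidene-5αH-decalin-4α-yl]methyl benzoate, via alkylborane 18 (not isolated)
Conditions: Sia2BH (from BH3·THF and 2-methylbut-2-ene), THF, 0 °C; then H2O2, pH 7 phosphate buffer, 0 → 23 °C
Reagents that add atoms: hydrogen peroxide, OO
Why: Hydroboration–oxidation: the bulky dialkylborane should add to the monosubstituted C12=C13 alkene much faster than to the 1,1-disubstituted C8=C17 alkene, boron going to terminal C13, and oxidation at neutral pH gives the primary alcohol while sparing the benzoate.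

**Step 12**
Reactants: 19 [6α-hydroxy-9β-(3-hydroxypropyl)-4β,10β-dimethyl-8-methylidene-5αH-decalin-4α-yl]methyl benzoate
Product: 20 [6α-hydroxy-4β,10β-dimethyl-8-methylidene-9β-(3-oxopropyl)-5αH-decalin-4α-yl]methyl benzoate
Conditions: TEMPO (cat.), PhI(OAc)2, CH2Cl2, 23 °C
Reagents that add atoms: none
Why: Oxoammonium (TEMPO) oxidation is selective for the unhindered primary alcohol over the hindered secondary 6α-hydroxyl and stops at the aldehyde.

**Step 13**
Reactants: 20 [6α-hydroxy-4β,10β-dimethyl-8-methylidene-9β-(3-oxopropyl)-5αH-decalin-4α-yl]methyl benzoate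
Product: 21 [9β-(but-3-yn-1-yl)-6α-hydroxy-4β,10β-dimethyl-8-methylidene-5αH-decalin-4α-yl]methyl benzoate
Conditions: TMSCHN2, LiN(iPr)2 (LDA), THF, −78 → 0 °C
Reagents that add atoms: (trimethylsilyl)diazomethane, C[Si](C)(C)C=[N+]=[N-]
Why: Colvin rearrangement (Seyferth–Gilbert-type homologation): lithiated trimethylsilyldiazomethane adds to the aldehyde, loss of lithium trimethylsilanolate and N2 gives an alkylidene carbene, and its 1,2-hydrogen shift forms the terminal alkyne C13≡C14; the low temperature spares the benzoate.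

**Step 14**
Reactants: 21 [9β-(but-3-yn-1-yl)-6α-hydroxy-4β,10β-dimethyl-8-methylidene-5αH-decalin-4α-yl]methyl benzoate
Product: 22 allyl 5-{6α-[(allyloxy)carbonyloxy]-4α-(benzoyloxymethyl)-4β,10β-dimethyl-8-methylidene-5αH-decalin-9β-yl}pent-2-ynoate
Conditions: LiN(iPr)2 (LDA, 2.3 equiv), THF, −78 °C; allyl chloroformate, −78 → 0 °C
Reagents that add atoms: allyl chloroformate, C=CCOC(=O)Cl
Why: Deprotonation of the alkyne and of the 6α-hydroxyl followed by acylation gives the allyl ynoate (C15) and the O6 allyl carbonate, which protects the alcohol and leaves together with the ester in the last step (acetylide acylation).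

**Step 15**
Reactants: 22 allyl 5-{6α-[(allyloxy)carbonyloxy]-4α-(benzoyloxymethyl)-4β,10β-dimethyl-8-methylidene-5αH-decalin-9β-yl}pent-2-ynoate
Product: 23 allyl (2Z)-5-{6α-[(allyloxy)carbonyloxy]-4α-(benzoyloxymethyl)-4β,10β-dimethyl-8-methylidene-5αH-decalin-9β-yl}-3-methylpent-2-enoate
Conditions: Me2CuLi (from CuI and MeLi), THF, −78 °C; MeOH, −78 °C; aq. NH4Cl
Reagents that add atoms: lithium dimethylcuprate, [Li+].C[Cu-]C
Why: Syn carbocupration of the ynoate: methyl (C16) adds to C13 and copper to C14 on the same side, and protonation at −78 °C with retention leaves C12 and the ester cis, i.e. the 13Z alkene; the cold quench prevents equilibration through the allenoate, and the esters and the carbonate should not react at this temperature.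

**Step 16**
Reactants: 23 allyl (2Z)-5-{6α-[(allyloxy)carbonyloxy]-4α-(benzoyloxymethyl)-4β,10β-dimethyl-8-methylidene-5αH-decalin-9β-yl}-3-methylpent-2-enoate
Product: 24 18-benzoyloxy-6α-hydroxylabda-8(17),13Z-dien-15-oic acid
Conditions: Pd(PPh3)4 (5 mol%), morpholine, THF, 23 °C; pH 4 buffer
Reagents that add atoms: none
Why: Tsuji–Trost deallylation: zerovalent palladium ionises the allyl ester and the allyl carbonate to π-allyl complexes that are captured by morpholine, the carbonate losing CO2, so the acid and the 6α-hydroxyl are freed under neutral conditions that leave the benzoate, both alkenes and all stereocentres untouched.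

**Compound list**

1 | 2-(3-chloropropyl)-2-methyl-1,3-dioxolane | ClCCCC1(C)OCCO1 | starting material
2 | [3-(2-methyl-1,3-dioxolan-2-yl)propyl]magnesium chloride | Cl[Mg]CCCC1(C)OCCO1 | intermediate
3 | 3-methylcyclohex-2-en-1-one | CC1=CC(=O)CCC1 | starting material
4 | allyl iodide (3-iodoprop-1-ene) | C=CCI | starting material
5 | chloromagnesium enolate (C8=C9) of (3R)-3-methyl-3-[3-(2-methyl-1,3-dioxolan-2-yl)propyl]cyclohexan-1-one (not isolated) | Cl[Mg]OC1=C[C@@](C)(CCCC2(C)OCCO2)CCC1 | intermediate
6 | (2R,3R)-2-allyl-3-methyl-3-[3-(2-methyl-1,3-dioxolan-2-yl)propyl]cyclohexan-1-one (allyl cis to methyl) | C=CC[C@H]1C(=O)CCC[C@]1(C)CCCC2(C)OCCO2 | intermediate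
7 | trimethylsilyl enol ether of 6, enol double bond C7=C8 (not isolated) | C=CC[C@H]1C(O[Si](C)(C)C)=CCC[C@]1(C)CCCC2(C)OCCO2 | intermediate
8 | 6-allyl-5-methyl-5-[3-(2-methyl-1,3-dioxolan-2-yl)propyl]cyclohex-2-en-1-one (stereocentres as in 6) | C=CC[C@H]1C(=O)C=CC[C@]1(C)CCCC2(C)OCCO2 | intermediate
9 | tert-butyldimethylsilyl dienol ether of 8, diene C8(OTBS)=C7–C6=C5 | C=CC[C@H]1C(O[Si](C)(C)C(C)(C)C)=CC=C[C@]1(C)CCCC2(C)OCCO2 | intermediate
10 | 9β-allyl-4,10β-dimethyl-4-[2-(tert-butyldimethylsilyloxy)ethoxy]-Δ6-octalin-8-one, C4 and C5 unassigned (not isolated) | O=C1C=CC2C(C)(OCCO[Si](C)(C)C(C)(C)C)CCC[C@]2(C)[C@H]1CC=C | intermediate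
11 | 1-allyl-5,8a-dimethyl-6,7,8,8a-tetrahydronaphthalen-2(1H)-one (8-oxo-4,6-diene, 9β-allyl, 10β-methyl) | O=C1C=CC2=C(C)CCC[C@]2(C)[C@H]1CC=C | intermediate
12 | 9β-allyl-4,10β-dimethyl-6α-(4,4,5,5-tetramethyl-1,3,2-dioxaborolan-2-yl)-Δ4-octalin-8-one (not isolated) | O=C1C[C@H](B3OC(C)(C)C(C)(C)O3)C2=C(C)CCC[C@]2(C)[C@H]1CC=C | intermediate
13 | 9β-allyl-4α-(hydroxymethyl)-4β,10β-dimethyl-Δ5-octalin-8-one | O=C1CC=C2[C@](C)(CO)CCC[C@]2(C)[C@H]1CC=C | intermediate
14 | (9β-allyl-4β,10β-dimethyl-8-oxo-Δ5-octalin-4α-yl)methyl benzoate | O=C1CC=C2[C@](C)(COC(=O)c3ccccc3)CCC[C@]2(C)[C@H]1CC=C | intermediate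
15 | (9β-allyl-5α,6α-epoxy-4β,10β-dimethyl-8-oxodecalin-4α-yl)methyl benzoate | O=C1C[C@@H]2O[C@@]23[C@](C)(COC(=O)c4ccccc4)CCC[C@]3(C)[C@H]1CC=C | intermediate
16 | (9β-allyl-6α-hydroxy-4β,10β-dimethyl-8-oxo-5αH-decalin-4α-yl)methyl benzoate | O=C1C[C@H](O)[C@H]2[C@](C)(COC(=O)c3ccccc3)CCC[C@]2(C)[C@H]1CC=C | intermediate
17 | (9β-allyl-6α-hydroxy-4β,10β-dimethyl-8-methylidene-5αH-decalin-4α-yl)methyl benzoate | C=C1C[C@H](O)[C@H]2[C@](C)(COC(=O)c3ccccc3)CCC[C@]2(C)[C@H]1CC=C | intermediate
18 | 17 with C13 bound to bis(3-methylbutan-2-yl)boryl in place of the terminal alkene (not isolated) | C=C1C[C@H](O)[C@H]2[C@](C)(COC(=O)c3ccccc3)CCC[C@]2(C)[C@H]1CCCB(C(C)C(C)C)C(C)C(C)C | intermediate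
19 | [6α-hydroxy-9β-(3-hydroxypropyl)-4β,10β-dimethyl-8-methylidene-5αH-decalin-4α-yl]methyl benzoate | C=C1C[C@H](O)[C@H]2[C@](C)(COC(=O)c3ccccc3)CCC[C@]2(C)[C@H]1CCCO | intermediate
20 | [6α-hydroxy-4β,10β-dimethyl-8-methylidene-9β-(3-oxopropyl)-5αH-decalin-4α-yl]methyl benzoate | C=C1C[C@H](O)[C@H]2[C@](C)(COC(=O)c3ccccc3)CCC[C@]2(C)[C@H]1CCC=O | intermediate
21 | [9β-(but-3-yn-1-yl)-6α-hydroxy-4β,10β-dimethyl-8-methylidene-5αH-decalin-4α-yl]methyl benzoate | C=C1C[C@H](O)[C@H]2[C@](C)(COC(=O)c3ccccc3)CCC[C@]2(C)[C@H]1CCC#C | intermediate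
22 | allyl 5-{6α-[(allyloxy)carbonyloxy]-4α-(benzoyloxymethyl)-4β,10β-dimethyl-8-methylidene-5αH-decalin-9β-yl}pent-2-ynoate | C=C1C[C@H](OC(=O)OCC=C)[C@H]2[C@](C)(COC(=O)c3ccccc3)CCC[C@]2(C)[C@H]1CCC#CC(=O)OCC=C | intermediate
23 | allyl (2Z)-5-{6α-[(allyloxy)carbonyloxy]-4α-(benzoyloxymethyl)-4β,10β-dimethyl-8-methylidene-5αH-decalin-9β-yl}-3-methylpent-2-enoate | C=C1C[C@H](OC(=O)OCC=C)[C@H]2[C@](C)(COC(=O)c3ccccc3)CCC[C@]2(C)[C@H]1CC/C(C)=C\C(=O)OCC=C | intermediate
24 | 18-benzoyloxy-6α-hydroxylabda-8(17),13Z-dien-15-oic acid | C=C1C[C@H](O)[C@H]2[C@](C)(COC(=O)c3ccccc3)CCC[C@]2(C)[C@H]1CC/C(C)=C\C(=O)O | target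

Total step count: 16. Longest linear sequence: 16 steps (1 → 24; 3 and 4 enter at step 2).

**Steps most likely to fail**

1. Step 5 (ring A closure; it depends on the dienol ether of step 4). What may go wrong: enolisation of 8 toward C9 instead of C5, or protodesilylation of the dienol ether before the ketal ionises, so that C5 never attacks C4. Fallback, from 8 back to 11: aqueous HCl in THF removes the ketal from 8 to give 6-allyl-5-methyl-5-(4-oxopentyl)cyclohex-2-en-1-one F1. Heating F1 with pyrrolidine and acetic acid in toluene with removal of water (or with KOtBu in t-BuOH) forms the extended dienamine or dienolate, whose γ-carbon C5 adds to the C4 ketone. Aldol and Michael adducts of the chain ketone are reversible under these conditions; dehydration to the conjugated dienone 11 is not (intramolecular vinylogous aldol condensation).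

2. Step 9 (reductive epoxide opening). What may go wrong: slow hydrogen transfer to the congested C5 radical, which allows loss of the C6 hydrogen to a 6-ketone or delivery of hydrogen from the wrong face (cis ring fusion). Fallback, from 14 back to 16: DBU in toluene at 60 °C moves the C5=C6 double bond into conjugation with the C8 ketone, the dienolate being protonated at C5 on the α face, to give the trans-fused enone (9β-allyl-4β,10β-dimethyl-8-oxo-5αH-Δ6-octalin-4α-yl)methyl benzoate F2. Copper-catalysed conjugate borylation (CuCl, Xantphos, NaOtBu, B2pin2, MeOH) adds boron to C6 from the α face, away from the C19 and C20 methyl groups, to give the 6α-boryl ketone F3. Oxidation with NaBO3 replaces boron by hydroxyl with retention and gives 16.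

3. Step 2 (key step). What may go wrong: incomplete or unselective C-allylation of the hindered magnesium enolate (proton transfer, O-allylation, low facial selectivity at C9); the coordinating ketal chain may also lower the enantioselectivity of the addition. Fallback, from 5 back to 6: the enolate 5 is quenched at −78 °C with allyl chloroformate and DMPU instead of allyl iodide, which gives allyl (3R)-3-methyl-3-[3-(2-methyl-1,3-dioxolan-2-yl)propyl]cyclohex-1-en-1-yl carbonate F4. Pd(PPh3)4 in THF then effects the decarboxylative Tsuji allylation, which returns the allyl group regiospecifically to C9 and gives 6; a chiral ligand on palladium can reinforce the C9 selectivity.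

**Further compounds**

F1 | step 5 | 6-allyl-5-methyl-5-(4-oxopentyl)cyclohex-2-en-1-one (stereocentres as in 8) | C=CC[C@H]1C(=O)C=CC[C@]1(C)CCCC(C)=O
F2 | step 9 | (9β-allyl-4β,10β-dimethyl-8-oxo-5αH-Δ6-octalin-4α-yl)methyl benzoate | O=C1C=C[C@H]2[C@](C)(COC(=O)c3ccccc3)CCC[C@]2(C)[C@H]1CC=C
F3 | step 9 | [9β-allyl-4β,10β-dimethyl-8-oxo-6α-(4,4,5,5-tetramethyl-1,3,2-dioxaborolan-2-yl)-5αH-decalin-4α-yl]methyl benzoate | O=C1C[C@H](B3OC(C)(C)C(C)(C)O3)[C@H]2[C@](C)(COC(=O)c4ccccc4)CCC[C@]2(C)[C@H]1CC=C
F4 | step 2 | allyl (3R)-3-methyl-3-[3-(2-methyl-1,3-dioxolan-2-yl)propyl]cyclohex-1-en-1-yl carbonate | C=CCOC(=O)OC1=C[C@@](C)(CCCC2(C)OCCO2)CCC1
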